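Ring C is disconnected at the O1–C8a aryl ether bond. Since O1 is then just the hydroxyl of a benzylic C2 carbinol, the (2S) centre is set early by hydrogenation of an aryl β-keto ester and is never touched again: a palladium-catalysed intramolecular O-arylation joins the free C2 hydroxyl to C8a of ring A and closes the pyran ring with retention. The cyclisation substrate is an open-chain 1,3-diaryl-1,3-dioxygenated propane: ring A carries a triflate at C8a, MOM on O5, geranyl at C6 and methoxy at C7; the future C4 carbonyl is masked as a TBS-protected carbinol, leaving the C2 hydroxyl as the only nucleophile.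

Key step: step 11

Remark: flavonoid numbering (O1, C2–C4, C4a, C5–C8, C8a) is used for all intermediates and geranyl means (2E)-3,7-dimethylocta-2,6-dien-1-yl; C4 is formed without control in step 7 and erased in step 13, so compounds 13–18 are carried as C4 epimer mixtures and are named and drawn as one epimer; the C4 hydroxyl is kept silylated through triflation and ring closure, because a free alkoxide ortho to the triflate could chelate palladium and be oxidised, or could take over the triflyl group.

Step 1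
Reactants: 1 5-methoxyresorcinol
Product: 2 3-methoxy-5-(triisopropylsilyloxy)phenol
Conditions: i-Pr3SiCl (1.0 equiv), imidazole, DMF, 0 °C to rt; 1 in twofold excess, the surplus recovered
Reagents that add atoms: triisopropylsilyl chloride, CC(C)[Si](Cl)(C(C)C)C(C)C
Why: Phenol O-silylation; the two hydroxyls of 1 are related by symmetry, so only one monosilyl ether can form, and the excess of diol should hold back double silylation.

Step 2
Reactants: 2 3-methoxy-5-(triisopropylsilyloxy)phenol
Product: 3 triisopropyl[3-methoxy-5-(methoxymethoxy)phenoxy]silane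
Conditions: MeOCH2Cl, i-Pr2NEt, CH2Cl2, 0 °C to rt
Reagents that add atoms: chloromethyl methyl ether, COCCl
Why: Williamson-type O-alkylation of the remaining phenol under an amine base that should leave the aryl silyl ether untouched.

Step 3
Reactants: 3 triisopropyl[3-methoxy-5-(methoxymethoxy)phenoxy]silane; 4 geranyl bromide
Product: 6 {4-[(2E)-3,7-dimethylocta-2,6-dien-1-yl]-3-methoxy-5-(methoxymethoxy)phenoxy}triisopropylsilane, via aryllithium 5 (not isolated)
Conditions: n-BuLi, THF, 0 °C; CuBr·SMe2 (10 mol%), then 4, −78 °C to rt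
Reagents that add atoms: none
Why: Directed ortho-metalation followed by copper-catalysed allylic substitution: the proton between OMOM and OMe is flanked by two lithium-coordinating oxygens while the positions next to the bulky, poorly coordinating OTIPS are shielded, and SN2 attack at the primary carbon of 4 should keep the E olefin.

Step 4
Reactants: 7 ethyl 3-(3,4-dimethoxyphenyl)-3-oxopropanoate
Product: 8 ethyl (3S)-3-(3,4-dimethoxyphenyl)-3-hydroxypropanoate
Conditions: RuCl2[(R)-BINAP] (0.5 mol%), H2 (20 bar), EtOH, 50 °C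
Reagents that add atoms: none
Why: Noyori asymmetric hydrogenation of a β-keto ester, in which the ester carbonyl chelates ruthenium and the (R)-BINAP ligand directs hydride to the ketone face that gives the (S)-aryl carbinol, the future C2.

Step 5
Reactants: 8 ethyl (3S)-3-(3,4-dimethoxyphenyl)-3-hydroxypropanoate
Product: 9 ethyl (3S)-3-(3,4-dimethoxyphenyl)-3-(triethylsilyloxy)propanoate
Conditions: Et3SiCl, imidazole, DMF, 0 °C to rt
Reagents that add atoms: chlorotriethylsilane, CC[Si](Cl)(CC)CC
Why: Silylation of a secondary alcohol under conditions too mild for retro-aldol cleavage or elimination of the β-hydroxy ester, so the carbinol configuration is untouched.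

Step 6
Reactants: 9 ethyl (3S)-3-(3,4-dimethoxyphenyl)-3-(triethylsilyloxy)propanoate
Product: 11 (3S)-3-(3,4-dimethoxyphenyl)-3-(triethylsilyloxy)propanal, via aluminium hemiacetal 10 (not isolated)
Conditions: i-Bu2AlH (1.1 equiv), CH2Cl2, −78 °C; MeOH, then aq. potassium sodium tartrate; used without delay
Reagents that add atoms: none
Why: Partial reduction of an ester, in which the tetrahedral aluminium hemiacetal, held at −78 °C and stabilised by the β-silyloxy oxygen, should collapse to the aldehyde only on work-up, without involving the stereocentre.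

Step 7
Reactants: 6 {4-[(2E)-3,7-dimethylocta-2,6-dien-1-yl]-3-methoxy-5-(methoxymethoxy)phenoxy}triisopropylsilane; 11 (3S)-3-(3,4-dimethoxyphenyl)-3-(triethylsilyloxy)propanal
Product: 13 (1S,3S)-3-(3,4-dimethoxyphenyl)-1-[3-geranyl-4-methoxy-2-(methoxymethoxy)-6-(triisopropylsilyloxy)phenyl]-3-(triethylsilyloxy)propan-1-ol, via aryllithium 12 (not isolated)
Conditions: 6 (1.2 equiv), s-BuLi, TMEDA, THF, −78 °C; then 11, −78 °C; AcOH in THF at −78 °C; Et3N-deactivated silica
Reagents that add atoms: none
Why: Directed ortho-metalation and 1,2-addition to an aldehyde: C4a is the only open position ortho to OMOM, the low temperature is meant to suppress silyl shift from oxygen to the lithiated carbon and deprotonation at the geranyl CH2, and the new C4 carbinol forms without control, which is harmless because step 13 oxidises it.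

Step 8
Reactants: 13 (1S,3S)-3-(3,4-dimethoxyphenyl)-1-[3-geranyl-4-methoxy-2-(methoxymethoxy)-6-(triisopropylsilyloxy)phenyl]-3-(triethylsilyloxy)propan-1-ol
Product: 14 (1S,3S)-1-(tert-butyldimethylsilyloxy)-3-(3,4-dimethoxyphenyl)-1-[3-geranyl-4-methoxy-2-(methoxymethoxy)-6-(triisopropylsilyloxy)phenyl]-3-(triethylsilyloxy)propane
Conditions: t-BuMe2SiOTf, 2,6-lutidine, CH2Cl2, −78 to −20 °C
Reagents that add atoms: tert-butyldimethylsilyl trifluoromethanesulfonate, CC(C)(C)[Si](C)(C)OS(=O)(=O)C(F)(F)F
Why: Silylation of a hindered secondary alcohol with a silyl triflate, fast enough at low temperature that the MOM acetal and the other silyl ethers should be left alone.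

Step 9
Reactants: 14 (1S,3S)-1-(tert-butyldimethylsilyloxy)-3-(3,4-dimethoxyphenyl)-1-[3-geranyl-4-methoxy-2-(methoxymethoxy)-6-(triisopropylsilyloxy)phenyl]-3-(triethylsilyloxy)propane
Product: 15 2-[(1S,3S)-1-(tert-butyldimethylsilyloxy)-3-(3,4-dimethoxyphenyl)-3-hydroxypropyl]-4-geranyl-5-methoxy-3-(methoxymethoxy)phenol
Conditions: Bu4NF (2.5 equiv), AcOH (2.5 equiv), THF, 0 °C to rt
Reagents that add atoms: none
Why: Fluoride-induced desilylation graded by rate: the aryl O–Si bond and the unhindered secondary TES ether should cleave well before the TBS ether at the congested C4 position, and the acetic acid buffer keeps the freed C2 oxygen protonated so that the TBS group does not migrate to it.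

Step 10
Reactants: 15 2-[(1S,3S)-1-(tert-butyldimethylsilyloxy)-3-(3,4-dimethoxyphenyl)-3-hydroxypropyl]-4-geranyl-5-methoxy-3-(methoxymethoxy)phenol
Product: 16 2-[(1S,3S)-1-(tert-butyldimethylsilyloxy)-3-(3,4-dimethoxyphenyl)-3-hydroxypropyl]-4-geranyl-5-methoxy-3-(methoxymethoxy)phenyl trifluoromethanesulfonate
Conditions: PhNTf2, Et3N, DMAP (cat.), CH2Cl2, 0 °C to rt
Reagents that add atoms: N-phenylbis(trifluoromethanesulfonimide), O=S(=O)(N(c1ccccc1)S(=O)(=O)C(F)(F)F)C(F)(F)F
Why: Sulfonylation of a phenol with a mild triflyl donor that does not react with a neutral secondary alcohol, so only the C8a oxygen is triflated.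

Step 11
Reactants: 16 2-[(1S,3S)-1-(tert-butyldimethylsilyloxy)-3-(3,4-dimethoxyphenyl)-3-hydroxypropyl]-4-geranyl-5-methoxy-3-(methoxymethoxy)phenyl trifluoromethanesulfonate
Product: 17 (2S,4S)-4-(tert-butyldimethylsilyloxy)-6-geranyl-7,3',4'-trimethoxy-5-(methoxymethoxy)flavan
Conditions: Pd(OAc)2 (5 mol%), racemic 2-(di-tert-butylphosphino)-1,1'-binaphthyl (6 mol%), Cs2CO3 (1.5 equiv), toluene, 80 °C, rigorously dry
Reagents that add atoms: none
Why: Zerovalent palladium, formed in the flask from Pd(OAc)2 and the phosphine, inserts into the C8a–OTf bond, the C2 hydroxyl binds and is deprotonated by Cs2CO3 with loss of triflate, and C–O reductive elimination from the seven-membered oxapalladacycle (Pd, C8a, C4a, C4, C3, C2, O) forms the O1–C8a bond. The closest known reaction type is the Buchwald–Hartwig-type palladium-catalysed intramolecular O-arylation of primary and secondary alcohols with aryl halides or sulfonates, which gives chromans. Ring C closes as a six-membered ring by attack of the tethered oxygen on the ipso carbon, formally an exo closure with respect to the departing triflate. No stereocentre is created, and C2 keeps its S configuration because the C2–O bond is never broken and the benzylic C2–H is not acidic under carbonate. The step needs reductive elimination to outrun β-hydride elimination of the palladium alkoxide, which the bulky electron-rich di-tert-butylbiarylphosphine favours, and it needs a single competent hydroxyl, which the substrate secures by carrying O4 as a TBS ether.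

Step 12
Reactants: 17 (2S,4S)-4-(tert-butyldimethylsilyloxy)-6-geranyl-7,3',4'-trimethoxy-5-(methoxymethoxy)flavan
Product: 18 (2S,4S)-6-geranyl-7,3',4'-trimethoxy-5-(methoxymethoxy)flavan-4-ol
Conditions: Bu4NF, THF, rt to 40 °C; Et3N-deactivated silica
Reagents that add atoms: none
Why: Fluoride cleavage of the last silyl ether under basic conditions, chosen because a flavan-4-ol with a trioxygenated ring A ionises readily at C4 in acid.

Step 13
Reactants: 18 (2S,4S)-6-geranyl-7,3',4'-trimethoxy-5-(methoxymethoxy)flavan-4-ol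
Product: 19 (2S)-6-geranyl-7,3',4'-trimethoxy-5-(methoxymethoxy)flavanone
Conditions: Dess–Martin periodinane, NaHCO3, CH2Cl2, 0 °C to rt
Reagents that add atoms: none
Why: Dess–Martin oxidation of a secondary benzylic alcohol, in which both C4 epimers converge on one ketone and the bicarbonate buffer should protect the acid-labile carbinol and leave the C2 centre and the olefins alone.

Step 14
Reactants: 19 (2S)-6-geranyl-7,3',4'-trimethoxy-5-(methoxymethoxy)flavanone
Product: 20 (2S)-6-geranyl-5-hydroxy-7,3',4'-trimethoxyflavanone (CNP0310479.1)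
Conditions: HCl (0.5 M) in MeOH–THF, 0 °C to rt
Reagents that add atoms: none
Why: Acid-catalysed acetal exchange with methanol; the MOM ether peri to the C4 carbonyl is especially labile because the freed phenol is held in a hydrogen bond to that carbonyl, so dilute acid at or below room temperature should suffice and spare the geranyl olefins and the C2 centre.

Compound list

1 | 5-methoxyresorcinol | COc1cc(O)cc(O)c1 | starting material
2 | 3-methoxy-5-(triisopropylsilyloxy)phenol | COc1cc(O)cc(O[Si](C(C)C)(C(C)C)C(C)C)c1 | intermediate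
3 | triisopropyl[3-methoxy-5-(methoxymethoxy)phenoxy]silane | COCOc1cc(OC)cc(O[Si](C(C)C)(C(C)C)C(C)C)c1 | intermediate
4 | geranyl bromide, (2E)-1-bromo-3,7-dimethylocta-2,6-diene | BrC/C=C(\C)CCC=C(C)C | starting material
5 | [2-methoxy-6-(methoxymethoxy)-4-(triisopropylsilyloxy)phenyl]lithium | [Li]c1c(OC)cc(O[Si](C(C)C)(C(C)C)C(C)C)cc1OCOC | intermediate (not isolated)
6 | {4-[(2E)-3,7-dimethylocta-2,6-dien-1-yl]-3-methoxy-5-(methoxymethoxy)phenoxy}triisopropylsilane | COCOc1cc(O[Si](C(C)C)(C(C)C)C(C)C)cc(OC)c1C/C=C(\C)CCC=C(C)C | intermediate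
7 | ethyl 3-(3,4-dimethoxyphenyl)-3-oxopropanoate | CCOC(=O)CC(=O)c1ccc(OC)c(OC)c1 | starting material
8 | ethyl (3S)-3-(3,4-dimethoxyphenyl)-3-hydroxypropanoate | COc1ccc([C@@H](O)CC(=O)OCC)cc1OC | intermediate
9 | ethyl (3S)-3-(3,4-dimethoxyphenyl)-3-(triethylsilyloxy)propanoate | COc1ccc([C@@H](O[Si](CC)(CC)CC)CC(=O)OCC)cc1OC | intermediate
10 | diisobutylaluminium hemiacetal of 9 (hemiacetal carbon undefined) | COc1ccc([C@@H](O[Si](CC)(CC)CC)CC(OCC)O[Al](CC(C)C)CC(C)C)cc1OC | intermediate (not isolated)
11 | (3S)-3-(3,4-dimethoxyphenyl)-3-(triethylsilyloxy)propanal | COc1ccc([C@@H](O[Si](CC)(CC)CC)CC=O)cc1OC | intermediate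
12 | [3-geranyl-4-methoxy-2-(methoxymethoxy)-6-(triisopropylsilyloxy)phenyl]lithium | [Li]c1c(OCOC)c(C/C=C(\C)CCC=C(C)C)c(OC)cc1O[Si](C(C)C)(C(C)C)C(C)C | intermediate (not isolated)
13 | (1S,3S)-3-(3,4-dimethoxyphenyl)-1-[3-geranyl-4-methoxy-2-(methoxymethoxy)-6-(triisopropylsilyloxy)phenyl]-3-(triethylsilyloxy)propan-1-ol | COc1ccc([C@@H](O[Si](CC)(CC)CC)C[C@H](O)c2c(O[Si](C(C)C)(C(C)C)C(C)C)cc(OC)c(C/C=C(\C)CCC=C(C)C)c2OCOC)cc1OC | intermediate
14 | (1S,3S)-1-(tert-butyldimethylsilyloxy)-3-(3,4-dimethoxyphenyl)-1-[3-geranyl-4-methoxy-2-(methoxymethoxy)-6-(triisopropylsilyloxy)phenyl]-3-(triethylsilyloxy)propane | COc1ccc([C@@H](O[Si](CC)(CC)CC)C[C@H](O[Si](C)(C)C(C)(C)C)c2c(O[Si](C(C)C)(C(C)C)C(C)C)cc(OC)c(C/C=C(\C)CCC=C(C)C)c2OCOC)cc1OC | intermediate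
15 | 2-[(1S,3S)-1-(tert-butyldimethylsilyloxy)-3-(3,4-dimethoxyphenyl)-3-hydroxypropyl]-4-geranyl-5-methoxy-3-(methoxymethoxy)phenol | COc1ccc([C@@H](O)C[C@H](O[Si](C)(C)C(C)(C)C)c2c(O)cc(OC)c(C/C=C(\C)CCC=C(C)C)c2OCOC)cc1OC | intermediate
16 | 2-[(1S,3S)-1-(tert-butyldimethylsilyloxy)-3-(3,4-dimethoxyphenyl)-3-hydroxypropyl]-4-geranyl-5-methoxy-3-(methoxymethoxy)phenyl trifluoromethanesulfonate | COc1ccc([C@@H](O)C[C@H](O[Si](C)(C)C(C)(C)C)c2c(OS(=O)(=O)C(F)(F)F)cc(OC)c(C/C=C(\C)CCC=C(C)C)c2OCOC)cc1OC | intermediate (key-step precursor)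
17 | (2S,4S)-4-(tert-butyldimethylsilyloxy)-6-geranyl-7,3',4'-trimethoxy-5-(methoxymethoxy)flavan | COc1ccc([C@@H]2C[C@H](O[Si](C)(C)C(C)(C)C)c3c(cc(OC)c(C/C=C(\C)CCC=C(C)C)c3OCOC)O2)cc1OC | intermediate (key-step product)
18 | (2S,4S)-6-geranyl-7,3',4'-trimethoxy-5-(methoxymethoxy)flavan-4-ol | COc1ccc([C@@H]2C[C@H](O)c3c(cc(OC)c(C/C=C(\C)CCC=C(C)C)c3OCOC)O2)cc1OC | intermediate
19 | (2S)-6-geranyl-7,3',4'-trimethoxy-5-(methoxymethoxy)flavanone | COc1ccc([C@@H]2CC(=O)c3c(cc(OC)c(C/C=C(\C)CCC=C(C)C)c3OCOC)O2)cc1OC | intermediate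
20 | (2S)-6-geranyl-5-hydroxy-7,3',4'-trimethoxyflavanone (CNP0310479.1) | COc1ccc([C@@H]2CC(=O)c3c(cc(OC)c(C/C=C(\C)CCC=C(C)C)c3O)O2)cc1OC | target

Total step count: 14 (ring A fragment: steps 1–3; aldehyde fragment: steps 4–6; union and completion: steps 7–14).
Longest linear sequence: 11 steps (steps 1–3, then 7–14).

Steps most likely to fail

Step 11. The palladium alkoxide may lose a β-hydride faster than it couples (oxidation at C2 with reduction of the C8a–OTf bond), carbonate may cleave the triflate at sulfur, or oxidative addition at the hindered C8a may be slow. The fallback closes ring C at the O1–C2 bond with inversion, so it needs the opposite carbinol configuration, and it sets out from 7. Hydrogenation of 7 with RuCl2[(S)-BINAP] should give ethyl (3R)-3-(3,4-dimethoxyphenyl)-3-hydroxypropanoate F1. Steps 5 to 9 are then run unchanged in this series: the TES ether F2, its aluminium hemiacetal F3 (not isolated), the (3R)-aldehyde F4, the carbinol adduct F5 (from aryllithium 12), the TBS ether F6 and the (3R)-hydroxy phenol F7. Intramolecular Mitsunobu etherification of F7 (PPh3, DIAD, THF, 0 °C) lets the phenol oxygen displace the activated C2 oxygen in an SN2 process, turning R into S, and the route is rejoined at 17. Partial ionisation at the electron-rich benzylic C2 could erode the enantiomeric purity in this variant, so it is kept as the second choice.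

Step 7. Deprotonation may occur at the benzylic, allylic CH2 of the geranyl group instead of at C4a, the silyl group may shift from oxygen to the lithiated carbon, or the hindered aryllithium may enolise the aldehyde. The fallback replaces the silyl ether by a second coordinating acetal, so that metalation occurs at a doubly activated site with no silicon next to it, and it sets out from 6. Bu4NF should give 4-geranyl-3-methoxy-5-(methoxymethoxy)phenol F8, and dihydropyran with PPTS the tetrahydropyranyl ether F9. n-BuLi in THF at −78 to −20 °C should then remove the proton between the two acetal oxygens to give the aryllithium F10, which is added to 11 at −78 °C to give the carbinol F11. t-BuMe2SiOTf and 2,6-lutidine at −78 °C give the TBS ether F12, and PPTS in MeOH at rt removes the THP acetal and the TES ether together, rejoining the route at 15.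

Step 9. Chemoselectivity may be lost: once the C2 oxygen is unveiled, the TBS group may migrate to it or be cleaved, or the TES ether may lag behind. The fallback unmasks the two oxygens one at a time by different mechanisms and sets out from 14. One equivalent of Bu4NF buffered with AcOH at −20 °C should cleave only the aryl O–Si bond and give the phenol F13, and PhNTf2 with Et3N gives the triflate F14. With ring A now deactivated by the triflate, PPTS in MeOH–CH2Cl2 at 0 °C should remove the TES ether alone, rejoining the route at 16.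

Further compounds

F1 | step 11 | ethyl (3R)-3-(3,4-dimethoxyphenyl)-3-hydroxypropanoate | COc1ccc([C@H](O)CC(=O)OCC)cc1OC
F2 | step 11 | ethyl (3R)-3-(3,4-dimethoxyphenyl)-3-(triethylsilyloxy)propanoate | COc1ccc([C@H](O[Si](CC)(CC)CC)CC(=O)OCC)cc1OC
F3 | step 11 | diisobutylaluminium hemiacetal of F2 (not isolated) | COc1ccc([C@H](O[Si](CC)(CC)CC)CC(OCC)O[Al](CC(C)C)CC(C)C)cc1OC
F4 | step 11 | (3R)-3-(3,4-dimethoxyphenyl)-3-(triethylsilyloxy)propanal | COc1ccc([C@H](O[Si](CC)(CC)CC)CC=O)cc1OC
F5 | step 11 | (1S,3R)-3-(3,4-dimethoxyphenyl)-1-[3-geranyl-4-methoxy-2-(methoxymethoxy)-6-(triisopropylsilyloxy)phenyl]-3-(triethylsilyloxy)propan-1-ol (C1 epimers, one drawn) | COc1ccc([C@H](O[Si](CC)(CC)CC)C[C@H](O)c2c(O[Si](C(C)C)(C(C)C)C(C)C)cc(OC)c(C/C=C(\C)CCC=C(C)C)c2OCOC)cc1OC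
F6 | step 11 | (1S,3R)-1-(tert-butyldimethylsilyloxy)-3-(3,4-dimethoxyphenyl)-1-[3-geranyl-4-methoxy-2-(methoxymethoxy)-6-(triisopropylsilyloxy)phenyl]-3-(triethylsilyloxy)propane | COc1ccc([C@H](O[Si](CC)(CC)CC)C[C@H](O[Si](C)(C)C(C)(C)C)c2c(O[Si](C(C)C)(C(C)C)C(C)C)cc(OC)c(C/C=C(\C)CCC=C(C)C)c2OCOC)cc1OC
F7 | step 11 | 2-[(1S,3R)-1-(tert-butyldimethylsilyloxy)-3-(3,4-dimethoxyphenyl)-3-hydroxypropyl]-4-geranyl-5-methoxy-3-(methoxymethoxy)phenol | COc1ccc([C@H](O)C[C@H](O[Si](C)(C)C(C)(C)C)c2c(O)cc(OC)c(C/C=C(\C)CCC=C(C)C)c2OCOC)cc1OC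
F8 | step 7 | 4-geranyl-3-methoxy-5-(methoxymethoxy)phenol | COCOc1cc(O)cc(OC)c1C/C=C(\C)CCC=C(C)C
F9 | step 7 | 2-[4-geranyl-3-methoxy-5-(methoxymethoxy)phenoxy]tetrahydro-2H-pyran (acetal carbon undefined) | COCOc1cc(OC2CCCCO2)cc(OC)c1C/C=C(\C)CCC=C(C)C
F10 | step 7 | [3-geranyl-4-methoxy-2-(methoxymethoxy)-6-(tetrahydro-2H-pyran-2-yloxy)phenyl]lithium (not isolated) | [Li]c1c(OCOC)c(C/C=C(\C)CCC=C(C)C)c(OC)cc1OC1CCCCO1
F11 | step 7 | (1S,3S)-3-(3,4-dimethoxyphenyl)-1-[3-geranyl-4-methoxy-2-(methoxymethoxy)-6-(tetrahydro-2H-pyran-2-yloxy)phenyl]-3-(triethylsilyloxy)propan-1-ol (C1 and acetal epimers) | COc1ccc([C@@H](O[Si](CC)(CC)CC)C[C@H](O)c2c(OC3CCCCO3)cc(OC)c(C/C=C(\C)CCC=C(C)C)c2OCOC)cc1OC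
F12 | step 7 | (1S,3S)-1-(tert-butyldimethylsilyloxy)-3-(3,4-dimethoxyphenyl)-1-[3-geranyl-4-methoxy-2-(methoxymethoxy)-6-(tetrahydro-2H-pyran-2-yloxy)phenyl]-3-(triethylsilyloxy)propane | COc1ccc([C@@H](O[Si](CC)(CC)CC)C[C@H](O[Si](C)(C)C(C)(C)C)c2c(OC3CCCCO3)cc(OC)c(C/C=C(\C)CCC=C(C)C)c2OCOC)cc1OC
F13 | step 9 | 2-[(1S,3S)-1-(tert-butyldimethylsilyloxy)-3-(3,4-dimethoxyphenyl)-3-(triethylsilyloxy)propyl]-4-geranyl-5-methoxy-3-(methoxymethoxy)phenol | COc1ccc([C@@H](O[Si](CC)(CC)CC)C[C@H](O[Si](C)(C)C(C)(C)C)c2c(O)cc(OC)c(C/C=C(\C)CCC=C(C)C)c2OCOC)cc1OC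
F14 | step 9 | 2-[(1S,3S)-1-(tert-butyldimethylsilyloxy)-3-(3,4-dimethoxyphenyl)-3-(triethylsilyloxy)propyl]-4-geranyl-5-methoxy-3-(methoxymethoxy)phenyl trifluoromethanesulfonate | COc1ccc([C@@H](O[Si](CC)(CC)CC)C[C@H](O[Si](C)(C)C(C)(C)C)c2c(OS(=O)(=O)C(F)(F)F)cc(OC)c(C/C=C(\C)CCC=C(C)C)c2OCOC)cc1OC
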